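Everything rests on disconnecting the diaryl ether between its oxygen, kept on ring B (the dioxygenated hydroquinone ring), and the ether carbon of ring A (the monophenol ring). In ring A the C–OH, the chain-bearing carbon and the ether carbon are mutually meta, so ring A is the aromatized form of a 5-alkylcyclohexane-1,3-dione whose two carbonyls are equivalent. The key step is a metal-free macrocyclizing addition–elimination: the ring B phenoxide attacks C3 of the derived 3-chlorocyclohex-2-enone, forming the carbon–oxygen bond and the 21-membered ring at once. Its precursor is that racemic chloroenone, tied through C5 and fourteen methylenes to a 3-alkyl-2,5-dimethoxyphenol; dehydrogenation and demethylation follow.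

Key step: step 9

Remark: the target has no stereocentre; 17 and 18 carry one (C5 of the six-membered ring) as racemates, 14 and 15 are diastereomer mixtures, and all these centres disappear by step 10.

Step 1
Reactants: 1 ω-pentadecalactone (oxacyclohexadecan-2-one)
Product: 3 methyl 15-bromopentadecanoate, via 15-bromopentadecanoic acid 2 (not isolated)
Conditions: HBr (33% in AcOH), 100 °C, sealed tube; evaporate; MeOH, H2SO4 (cat.), reflux
Reagents that add atoms: hydrogen bromide, Br; methanol, CO
Why: Acid-promoted SN2 opening of the lactone at its O–CH2 carbon by bromide, then Fischer esterification, should give the ω-bromo ester, which holds the fourteen methylenes and the future C5 of ring A.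

Step 2
Reactants: 4 3-bromo-2-hydroxy-5-methoxybenzaldehyde
Product: 5 3-bromo-2,5-dimethoxybenzaldehyde
Conditions: MeI, K2CO3, DMF, rt
Reagents that add atoms: iodomethane, CI
Why: Williamson ether synthesis on the acidic, chelated phenol should cap the ring B oxygen that must not take part in the later ring closure.

Step 3
Reactants: 3 methyl 15-bromopentadecanoate; 5 3-bromo-2,5-dimethoxybenzaldehyde
Product: 7 methyl 15-(3-formyl-2,5-dimethoxyphenyl)pentadecanoate, via alkylzinc bromide 6 (not isolated)
Conditions: 3, Zn dust, I2 (5 mol%), DMA, 80 °C; then 5, Pd(OAc)2 (2 mol%), SPhos (4 mol%), THF, rt → 45 °C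
Reagents that add atoms: none
Why: Negishi sp3–sp2 cross-coupling: the primary alkylzinc bromide tolerates the ester and the aryl aldehyde, and the biaryl dialkylphosphine should cope with the ortho-methoxy aryl bromide.

Step 4
Reactants: 7 methyl 15-(3-formyl-2,5-dimethoxyphenyl)pentadecanoate
Product: 9 methyl 15-(3-hydroxy-2,5-dimethoxyphenyl)pentadecanoate, via aryl formate 8 (not isolated)
Conditions: mCPBA, CH2Cl2, 0 °C → rt; aq. Na2S2O3 wash; then K2CO3, MeOH, rt
Reagents that add atoms: 3-chloroperoxybenzoic acid, OOC(=O)c1cccc(Cl)c1
Why: Baeyer–Villiger (Dakin-type) oxidation: the ortho-methoxy group should favour aryl over hydride migration, and methanolysis of the formate frees the one phenol that becomes the ether oxygen.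

Step 5
Reactants: 9 methyl 15-(3-hydroxy-2,5-dimethoxyphenyl)pentadecanoate
Product: 10 15-(3-hydroxy-2,5-dimethoxyphenyl)pentadecanal
Conditions: iBu2AlH (2.2 equiv), CH2Cl2, −78 °C; MeOH, then aq. potassium sodium tartrate
Reagents that add atoms: none
Why: Partial ester reduction: the aluminium hemiacetal should persist at −78 °C and collapse to the aldehyde only on work-up, one equivalent of hydride being spent on the phenol.

Step 6
Reactants: 10 15-(3-hydroxy-2,5-dimethoxyphenyl)pentadecanal; 11 1-(triphenylphosphoranylidene)propan-2-one
Product: 12 (E)-18-(3-hydroxy-2,5-dimethoxyphenyl)octadec-3-en-2-one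
Conditions: toluene, 90 °C
Reagents that add atoms: none
Why: Wittig olefination with a stabilized ylide should give the E-enone without added base, so the free phenol is no obstacle; the alkene geometry is consumed in step 7.

Step 7
Reactants: 12 (E)-18-(3-hydroxy-2,5-dimethoxyphenyl)octadec-3-en-2-one; 13 diethyl malonate
Product: 16 5-[14-(3-hydroxy-2,5-dimethoxyphenyl)tetradecyl]cyclohexane-1,3-dione, via keto ester 14 (not isolated), via keto acid 15 (not isolated)
Conditions: NaOEt (2.5 equiv), EtOH, reflux; then aq. NaOH, reflux; then aq. HCl (pH 1), 90 °C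
Reagents that add atoms: none
Why: Michael addition, intramolecular Claisen (Dieckmann-type) condensation, saponification and decarboxylation are the standard entry to 5-substituted cyclohexane-1,3-diones; the phenoxide is a spectator and the product is achiral because both ring arms are alike.

Step 8
Reactants: 16 5-[14-(3-hydroxy-2,5-dimethoxyphenyl)tetradecyl]cyclohexane-1,3-dione
Product: 17 3-chloro-5-[14-(3-hydroxy-2,5-dimethoxyphenyl)tetradecyl]cyclohex-2-en-1-one (racemic)
Conditions: (COCl)2 (1.3 equiv), CH2Cl2, 0 °C → rt; aq. NaHCO3 work-up
Reagents that add atoms: oxalyl chloride, ClC(=O)C(=O)Cl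
Why: Vinylogous acid chloride formation: the enolized dione is acylated and chloride displaces the oxalate by addition–elimination, while the neutral phenol should be inert without base; the symmetric dione can give only one chloroenone, whose C5 centre forms as a racemate.

Step 9
Reactants: 17 3-chloro-5-[14-(3-hydroxy-2,5-dimethoxyphenyl)tetradecyl]cyclohex-2-en-1-one
Product: 18 racemic macrocyclic vinylogous ester: a 3-aryloxycyclohex-2-en-1-one whose ether oxygen sits on C3 of the 2,5-dimethoxyphenyl ring and whose C5 is tied to C1 of that ring by a (CH2)14 chain (21-membered ring)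
Conditions: Cs2CO3 (3 equiv), MeCN, 70 °C; 17 in THF added by syringe pump over 12 h (final 1 mM), argon
Reagents that add atoms: none
Why: The caesium phenoxide of ring B adds to C3 of the β-chloroenone and the chloro-enolate formed expels chloride, an addition–elimination (vinylogous acyl substitution) at a trigonal carbon. The closest known reaction is the carbonate-mediated condensation of phenols with 3-chlorocyclohex-2-en-1-one to 3-aryloxycyclohexenones, applied here within one molecule. The 21-membered ring closes in the 21-exo-trig mode, since the attacked C2=C3 bond lies outside the ring that forms. No stereocentre is created, because C3 stays trigonal, and the racemic C5 centre is untouched and erased in step 10. The step needs ring closure to beat oligomerization, which slow addition to about 1 mM and the large caesium counter-ion should secure, and it needs a single oxygen to attack a single carbon, which the two methyl ethers on ring B and the lone electrophilic carbon of the chloroenone guarantee. Attack through oxygen and not through a ring carbon of the phenoxide is expected for this hard, acyl-type electrophile in a polar aprotic medium.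

Step 10
Reactants: 18 racemic macrocyclic vinylogous ester
Product: 19 1^2,1^5-dimethoxy-2-oxa-1(1,3),3(1,3)-dibenzenacycloheptadecaphan-3^5-ol (the target with both ring B hydroxyls as methyl ethers)
Conditions: Pd(OCOCF3)2 (5 mol%), 2-(dimethylamino)pyridine (10 mol%), TsOH·H2O (20 mol%), O2 (1 atm), DMSO, 80 °C
Reagents that add atoms: none
Why: Palladium-catalysed aerobic dehydrogenation of a cyclohexenone: α′-palladation at C6 and β-hydride loss from C5 should give the cross-conjugated dienone, which tautomerizes to the ring A phenol and removes the racemic centre.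

Step 11
Reactants: 19 1^2,1^5-dimethoxy-2-oxa-1(1,3),3(1,3)-dibenzenacycloheptadecaphan-3^5-ol
Product: 20 2-oxa-1(1,3),3(1,3)-dibenzenacycloheptadecaphane-1^2,1^5,3^5-triol (CNP0393720.0)
Conditions: BBr3 (6 equiv), CH2Cl2, −78 °C → rt; degassed MeOH/H2O quench, argon
Reagents that add atoms: none
Why: Lewis acid cleavage of the two aryl methyl ethers (boron tribromide demethylation) should leave the diaryl ether untouched; air is excluded because the hydroxyhydroquinone ring oxidizes easily.

Compound list
1 | ω-pentadecalactone (oxacyclohexadecan-2-one) | O=C1CCCCCCCCCCCCCCO1 | starting material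
2 | 15-bromopentadecanoic acid | OC(=O)CCCCCCCCCCCCCCBr | intermediate
3 | methyl 15-bromopentadecanoate | COC(=O)CCCCCCCCCCCCCCBr | intermediate
4 | 3-bromo-2-hydroxy-5-methoxybenzaldehyde | COc1cc(Br)c(O)c(C=O)c1 | starting material
5 | 3-bromo-2,5-dimethoxybenzaldehyde | COc1cc(Br)c(OC)c(C=O)c1 | intermediate
6 | (15-methoxy-15-oxopentadecyl)zinc bromide | COC(=O)CCCCCCCCCCCCCC[Zn]Br | intermediate
7 | methyl 15-(3-formyl-2,5-dimethoxyphenyl)pentadecanoate | COC(=O)CCCCCCCCCCCCCCc1cc(OC)cc(C=O)c1OC | intermediate
8 | methyl 15-[3-(formyloxy)-2,5-dimethoxyphenyl]pentadecanoate | COC(=O)CCCCCCCCCCCCCCc1cc(OC)cc(OC=O)c1OC | intermediate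
9 | methyl 15-(3-hydroxy-2,5-dimethoxyphenyl)pentadecanoate | COC(=O)CCCCCCCCCCCCCCc1cc(OC)cc(O)c1OC | intermediate
10 | 15-(3-hydroxy-2,5-dimethoxyphenyl)pentadecanal | O=CCCCCCCCCCCCCCCc1cc(OC)cc(O)c1OC | intermediate
11 | 1-(triphenylphosphoranylidene)propan-2-one | CC(=O)C=P(c1ccccc1)(c1ccccc1)c1ccccc1 | starting material
12 | (E)-18-(3-hydroxy-2,5-dimethoxyphenyl)octadec-3-en-2-one | CC(=O)/C=C/CCCCCCCCCCCCCCc1cc(OC)cc(O)c1OC | intermediate
13 | diethyl malonate | CCOC(=O)CC(=O)OCC | starting material
14 | ethyl 6-[14-(3-hydroxy-2,5-dimethoxyphenyl)tetradecyl]-2,4-dioxocyclohexane-1-carboxylate (diastereomer mixture, present as sodium enolate) | CCOC(=O)C1C(CCCCCCCCCCCCCCc2cc(OC)cc(O)c2OC)CC(=O)CC1=O | intermediate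
15 | 6-[14-(3-hydroxy-2,5-dimethoxyphenyl)tetradecyl]-2,4-dioxocyclohexane-1-carboxylic acid (diastereomer mixture) | OC(=O)C1C(CCCCCCCCCCCCCCc2cc(OC)cc(O)c2OC)CC(=O)CC1=O | intermediate
16 | 5-[14-(3-hydroxy-2,5-dimethoxyphenyl)tetradecyl]cyclohexane-1,3-dione (achiral) | O=C1CC(=O)CC(CCCCCCCCCCCCCCc2cc(OC)cc(O)c2OC)C1 | intermediate
17 | 3-chloro-5-[14-(3-hydroxy-2,5-dimethoxyphenyl)tetradecyl]cyclohex-2-en-1-one (racemic) | O=C1C=C(Cl)CC(CCCCCCCCCCCCCCc2cc(OC)cc(O)c2OC)C1 | intermediate
18 | racemic macrocyclic vinylogous ester: 3-aryloxycyclohex-2-en-1-one, ether oxygen on C3 of the 2,5-dimethoxyphenyl ring, enone C5 joined to C1 of that ring by (CH2)14 | O=C1C=C2CC(C1)CCCCCCCCCCCCCCc1cc(OC)cc(O2)c1OC | intermediate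
19 | 1^2,1^5-dimethoxy-2-oxa-1(1,3),3(1,3)-dibenzenacycloheptadecaphan-3^5-ol | Oc1cc2cc(c1)Oc1cc(OC)cc(c1OC)CCCCCCCCCCCCCC2 | intermediate
20 | 2-oxa-1(1,3),3(1,3)-dibenzenacycloheptadecaphane-1^2,1^5,3^5-triol (CNP0393720.0) | Oc1cc2cc(c1)Oc1cc(O)cc(c1O)CCCCCCCCCCCCCC2 | target

Total steps: 11
Longest linear sequence: 10 steps (1 → 3 → 7 → 9 → 10 → 12 → 16 → 17 → 18 → 19 → 20; the branch from 4 is equally long)

Steps most likely to fail

Step 9. Ring closure may lose against intermolecular substitution, so that oligomers form, and the chloroenone may slowly be hydrolysed or self-condense under carbonate during the long addition. Fallback: setting out from 17, the six-membered ring is dehydrogenated first (conditions of step 10) to 3-chloro-5-[14-(3-hydroxy-2,5-dimethoxyphenyl)tetradecyl]phenol F1. The same carbon–oxygen bond is then closed on the aromatic ring by palladium-catalysed intramolecular aryl ether coupling (Pd(OAc)2, tBuXPhos, K3PO4, toluene, 100 °C, slow addition to 1 mM). The ring A phenol cannot reach its own ring and should stay free, so the product is 19, where the route is rejoined.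

Step 8. The free phenol or the electron-rich ring B may be acylated alongside the dione, or the chloroenone may revert to the dione on work-up. Fallback: setting out from 16, the acidity gap between the vinylogous acid and the phenol is used instead. TsCl with one equivalent of Et3N (CH2Cl2, 0 °C) should sulfonylate only the dione enolate and give 5-[14-(3-hydroxy-2,5-dimethoxyphenyl)tetradecyl]-3-oxocyclohex-1-en-1-yl 4-methylbenzenesulfonate F2. Under the conditions of step 9 this should cyclize with tosylate as the leaving group to 18, where the route is rejoined.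

Step 10. α′-C–H palladation of the electron-rich vinylogous ester may be slow, the acid co-catalyst may cleave the enol ether linkage, and ring B may be over-oxidized. Fallback: setting out from 18, the kinetic α′-enolate (LiN(iPr)2, THF, −78 °C) is trapped with PhSeCl to give the racemic 6-(phenylselanyl) derivative of the macrocyclic enone F3. Oxidation (H2O2, pyridine, CH2Cl2, 0 °C) and selenoxide syn-elimination give the dienone, which tautomerizes to 19, where the route is rejoined.

Further compounds
F1 | step 9 | 3-chloro-5-[14-(3-hydroxy-2,5-dimethoxyphenyl)tetradecyl]phenol | Oc1cc(Cl)cc(CCCCCCCCCCCCCCc2cc(OC)cc(O)c2OC)c1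
F2 | step 8 | 5-[14-(3-hydroxy-2,5-dimethoxyphenyl)tetradecyl]-3-oxocyclohex-1-en-1-yl 4-methylbenzenesulfonate (racemic) | Cc1ccc(cc1)S(=O)(=O)OC1=CC(=O)CC(CCCCCCCCCCCCCCc2cc(OC)cc(O)c2OC)C1
F3 | step 10 | 6-(phenylselanyl) derivative of macrocyclic enone 18, selenium on the carbon between C=O and C5 (racemic, diastereomer mixture) | O=C1C=C2CC(C1[Se]c1ccccc1)CCCCCCCCCCCCCCc1cc(OC)cc(O2)c1OC
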